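## Retrosynthetic overview

Terpenoid numbering is used: ring A = C1–C5 and C10, ring B = C5–C10, C4 carries the gem-dimethyl group, C9 is the quaternary carbon, C11–C15 is the side chain with the carbinol at C13.

1. The C7 acetate comes from the 6,7-diol; ring B is opened at C6–C7 (pinacol retron of the cis-diol) to a dialdehyde; the C13 carbinol is cut at C12–C13 (lithiation–borylation of a C12 boronic ester with an (R)-but-3-en-2-yl carbamate).
2. Ring A: the fully substituted C5=C10 double bond shared by rings A and B, flanked by the gem-dimethyl carbon C4 and the oxygenated C6, is the retron of a Diels–Alder reaction of an ynal (C10≡C5–C6HO) with 4-methylpenta-1,3-diene (C1–C4); C2=C3 is hydrogenated afterwards.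
3. C8/C9 (tertiary/quaternary pair): enantioselective Ireland–Claisen rearrangement of an (E)-enynyl propanoate places the alkyne, a vinyl group (C11=C12) and the C7 carboxyl around C9 in one step.
4. Order of ring formation: ring A (step 6), then ring B (step 13).

Key step: step 6

Assumption: the (4S,5S) bromoborane of step 2 is taken to deliver the (2S,3R) acid by analogy with simple allylic propanoates; should the first run show the opposite sense, the (4R,5R) reagent is used with no other change.

## Route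

Step 1
Reactants: 1 (2E)-3-methylpent-2-en-4-yn-1-ol
Product: 2 (2E)-3-methylpent-2-en-4-yn-1-yl propanoate
Conditions: EtCOCl, Et3N, DMAP (cat.), CH2Cl2, 0 °C to rt
Reagents that add atoms: propanoyl chloride, CCC(=O)Cl
Why: DMAP-catalysed acylation of a primary allylic alcohol with an acid chloride should be clean, forms no stereocenter and leaves the (E)-alkene untouched.

Step 2
Reactants: 2 (2E)-3-methylpent-2-en-4-yn-1-yl propanoate
Product: 5 (2S,3R)-3-ethenyl-2,3-dimethylpent-4-ynoic acid, via boron enolate 3 (not isolated), via boron carboxylate 4 (not isolated)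
Conditions: (4S,5S)-2-bromo-1,3-bis{[3,5-bis(trifluoromethyl)phenyl]sulfonyl}-4,5-diphenyl-1,3,2-diazaborolidine (1.2 equiv), i-Pr2NEt, CH2Cl2, −78 °C, then −20 °C; aqueous work-up
Reagents that add atoms: none
Why: Enantioselective Ireland–Claisen rearrangement of a chiral boron ester enolate, in which soft enolisation should give the Z(O)-enolate whose chair transition state (enolate methyl and alkynyl group equatorial, alkene methyl axial) sets the C2/C3 relative configuration, while the C2-symmetric bis-sulfonamide ligand on boron selects the enolate face and so the absolute configuration.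

Step 3
Reactants: 5 (2S,3R)-3-ethenyl-2,3-dimethylpent-4-ynoic acid
Product: 7 ethyl (2S,3R)-3-ethenyl-6,6-diethoxy-2,3-dimethylhex-4-ynoate, via ethyl ester 6 (not isolated)
Conditions: HC(OEt)3 (solvent), 100 °C; then ZnI2 (5 mol %), 135 °C, EtOH distilled off
Reagents that add atoms: triethyl orthoformate, CCOC(OCC)OCC
Why: Orthoester esterification of the acid followed by ZnI2-catalysed condensation of the terminal alkyne with the orthoformate (acetylenic acetal formation) caps the alkyne with the masked formyl carbon under non-basic conditions that leave both stereocenters untouched.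

Step 4
Reactants: 7 ethyl (2S,3R)-3-ethenyl-6,6-diethoxy-2,3-dimethylhex-4-ynoate
Product: 8 ethyl (2S,3R)-6,6-diethoxy-2,3-dimethyl-3-[2-(4,4,5,5-tetramethyl-1,3,2-dioxaborolan-2-yl)ethyl]hex-4-ynoate
Conditions: pinacolborane (1.2 equiv), [Ir(cod)Cl]2 (1.5 mol %), dppe (3 mol %), CH2Cl2, rt
Reagents that add atoms: pinacolborane, CC1(C)OBOC1(C)C
Why: Iridium-catalysed anti-Markovnikov hydroboration should prefer the monosubstituted vinyl group over the internal alkyne that is shielded by the quaternary carbon and the acetal, and it forms no stereocenter.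

Step 5
Reactants: 8 ethyl (2S,3R)-6,6-diethoxy-2,3-dimethyl-3-[2-(4,4,5,5-tetramethyl-1,3,2-dioxaborolan-2-yl)ethyl]hex-4-ynoate
Product: 9 ethyl (2S,3R)-2,3-dimethyl-6-oxo-3-[2-(4,4,5,5-tetramethyl-1,3,2-dioxaborolan-2-yl)ethyl]hex-4-ynoate
Conditions: HCO2H, H2O, CH2Cl2, 0 °C to rt
Reagents that add atoms: water, O
Why: Acid-catalysed acetal hydrolysis unmasks the conjugated ynal that serves as the activated dienophile, while the ester and the alkyl pinacol boronate are stable to aqueous formic acid.

Step 6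
Reactants: 9 ethyl (2S,3R)-2,3-dimethyl-6-oxo-3-[2-(4,4,5,5-tetramethyl-1,3,2-dioxaborolan-2-yl)ethyl]hex-4-ynoate, 10 4-methylpenta-1,3-diene
Product: 11 ethyl (2S,3R)-3-(2-formyl-3,3-dimethylcyclohexa-1,4-dien-1-yl)-2,3-dimethyl-5-(4,4,5,5-tetramethyl-1,3,2-dioxaborolan-2-yl)pentanoate
Conditions: neat 10 (20 equiv), BHT (cat.), sealed tube, 120 °C
Reagents that add atoms: none
Why: A concerted but asynchronous thermal [4+2] cycloaddition joins the CH2 terminus of the diene to the β-carbon of the ynal (the alkyne carbon on the quaternary centre) and the CMe2 terminus to the α-carbon, so that both new σ-bonds of ring A, its gem-dimethyl quaternary carbon and the tetrasubstituted ring-fusion alkene arise together. The closest known reaction type is the intermolecular Diels–Alder reaction of acetylenic aldehydes and esters with 4-methylpenta-1,3-diene and related 1,1-disubstituted dienes, which gives 6,6-dimethylcyclohexa-1,4-diene-1-carbonyl compounds. Ring A is closed by suprafacial addition of the four diene carbons across one π-bond of the alkyne (intermolecular six-membered cycloaddition), and the resulting cyclohexa-1,4-diene cannot aromatise because of its quaternary carbon. No stereocenter is formed, and the two existing ones lie on sp3 carbons outside the reacting π-system, the one α to the ester not being enolised under neutral thermal conditions. The step needs regioselectivity and periselectivity over ene and [2+2] pathways: the larger HOMO coefficient at the unsubstituted diene terminus pairs with the β-carbon of the ynal ("ortho" orientation), sterics reinforce this because the bulky quaternary substituent meets the CH2 end, and the absence of a Lewis acid disfavours the stepwise cationic ene and [2+2] channels. The formyl group that activates the alkyne is kept as the carbon that later closes ring B.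

Step 7
Reactants: 11 ethyl (2S,3R)-3-(2-formyl-3,3-dimethylcyclohexa-1,4-dien-1-yl)-2,3-dimethyl-5-(4,4,5,5-tetramethyl-1,3,2-dioxaborolan-2-yl)pentanoate
Product: 12 ethyl (2S,3R)-3-(2-formyl-3,3-dimethylcyclohex-1-en-1-yl)-2,3-dimethyl-5-(4,4,5,5-tetramethyl-1,3,2-dioxaborolan-2-yl)pentanoate
Conditions: H2 (1 atm), RhCl(PPh3)3 (5 mol %), benzene, rt
Reagents that add atoms: none
Why: Homogeneous hydrogenation with RhCl(PPh3)3 should reduce the cis-disubstituted ring alkene and leave the tetrasubstituted conjugated alkene and the hindered aldehyde untouched, and no vinyl group is present at this stage.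

Step 8
Reactants: 12 ethyl (2S,3R)-3-(2-formyl-3,3-dimethylcyclohex-1-en-1-yl)-2,3-dimethyl-5-(4,4,5,5-tetramethyl-1,3,2-dioxaborolan-2-yl)pentanoate
Product: 13 (2S,3R)-3-[2-(hydroxymethyl)-3,3-dimethylcyclohex-1-en-1-yl]-2,3-dimethyl-5-(4,4,5,5-tetramethyl-1,3,2-dioxaborolan-2-yl)pentan-1-ol
Conditions: i-Bu2AlH (5 equiv), CH2Cl2, −78 to 0 °C; aqueous KNaC4H4O6
Reagents that add atoms: none
Why: Hydride reduction with i-Bu2AlH converts the aldehyde and the ethyl ester into primary alcohols without touching the alkyl pinacol boronate or the stereocenters.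

Step 9
Reactants: 13 (2S,3R)-3-[2-(hydroxymethyl)-3,3-dimethylcyclohex-1-en-1-yl]-2,3-dimethyl-5-(4,4,5,5-tetramethyl-1,3,2-dioxaborolan-2-yl)pentan-1-ol
Product: 14 bis(trimethylsilyl) ether of 13
Conditions: Me3SiCl, Et3N, CH2Cl2, 0 °C; filtered, concentrated, used directly
Reagents that add atoms: chlorotrimethylsilane, C[Si](C)(C)Cl
Why: O-Silylation removes both hydroxyl protons before the organolithium step, and the trimethylsilyl ethers are cleaved again by the basic oxidative work-up of step 11.

Step 10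
Reactants: 15 (2R)-but-3-en-2-ol
Product: 16 (2R)-but-3-en-2-yl N,N-di(propan-2-yl)carbamate
Conditions: i-Pr2NCOCl, Et3N, CH2Cl2, reflux
Reagents that add atoms: N,N-di(propan-2-yl)carbamoyl chloride, CC(C)N(C(C)C)C(=O)Cl
Why: Carbamoylation at oxygen leaves the carbinol configuration untouched and installs the directing and leaving group for lithiation–borylation.

Step 11
Reactants: 14 bis(trimethylsilyl) ether of 13, 16 (2R)-but-3-en-2-yl N,N-di(propan-2-yl)carbamate
Product: 20 (2S,3R,6S)-3-[2-(hydroxymethyl)-3,3-dimethylcyclohex-1-en-1-yl]-2,3,6-trimethyloct-7-ene-1,6-diol, via lithiated carbamate 17 (not isolated), via boronate complex 18 (not isolated), via tertiary boronic ester 19 (not isolated)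
Conditions: 16 (1.4 equiv), s-BuLi (1.3 equiv), TMEDA, Et2O, −78 °C; then 14, −78 °C to rt; then NaOH, H2O2, THF–H2O, 0 °C to rt
Reagents that add atoms: hydrogen peroxide, OO
Why: Lithiation–borylation, in which deprotonation α to oxygen and borylation at that carbon both proceed with retention, the primary alkyl group then migrates from boron to carbon with inversion as the carbamate leaves, and oxidation of the tertiary C–B bond with retention gives the (S)-tertiary allylic alcohol, so that the new stereocenter is relayed from (R)-but-3-en-2-ol while aqueous hydroxide also cleaves the silyl ethers.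

Step 12
Reactants: 20 (2S,3R,6S)-3-[2-(hydroxymethyl)-3,3-dimethylcyclohex-1-en-1-yl]-2,3,6-trimethyloct-7-ene-1,6-diol
Product: 21 (2S,3R,6S)-3-(2-formyl-3,3-dimethylcyclohex-1-en-1-yl)-6-hydroxy-2,3,6-trimethyloct-7-enal
Conditions: (COCl)2, DMSO, CH2Cl2, −78 °C; then i-Pr2NEt, −78 to −20 °C
Reagents that add atoms: none
Why: Swern oxidation converts both primary alcohols into aldehydes at low temperature, where the stereocenter α to the new formyl group should not epimerise and the tertiary allylic alcohol is inert.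

Step 13
Reactants: 21 (2S,3R,6S)-3-(2-formyl-3,3-dimethylcyclohex-1-en-1-yl)-6-hydroxy-2,3,6-trimethyloct-7-enal
Product: 22 (1S,2R,3S,4R)-4-[(3S)-3-hydroxy-3-methylpent-4-en-1-yl]-3,4,8,8-tetramethyl-1,2,3,4,5,6,7,8-octahydronaphthalene-1,2-diol
Conditions: SmI2 (3 equiv), t-BuOH (2 equiv), THF, −78 °C to rt
Reagents that add atoms: none
Why: SmI2-mediated intramolecular pinacol coupling, in which the ketyl of the conjugated aldehyde adds to the second formyl group within a samarium chelate that enforces the cis-diol, and a chair-like transition state places the C2 oxygen equatorial and trans to the neighbouring methyl group and the allylic C1 oxygen pseudoaxial, away from the gem-dimethyl group, which sets both carbinol centres as (1S,2R).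

Step 14
Reactants: 22 (1S,2R,3S,4R)-4-[(3S)-3-hydroxy-3-methylpent-4-en-1-yl]-3,4,8,8-tetramethyl-1,2,3,4,5,6,7,8-octahydronaphthalene-1,2-diol
Product: 23 (1S,2R,3S,4R)-1-hydroxy-4-[(3S)-3-hydroxy-3-methylpent-4-en-1-yl]-3,4,8,8-tetramethyl-1,2,3,4,5,6,7,8-octahydronaphthalen-2-yl acetate
Conditions: Ac2O (1.2 equiv), pyridine, CH2Cl2, 0 °C
Reagents that add atoms: acetic anhydride, CC(=O)OC(C)=O
Why: Acylation with acetic anhydride in pyridine should take place at the equatorial, less hindered secondary hydroxyl and not at the pseudoaxial allylic hydroxyl next to the gem-dimethyl group or at the tertiary hydroxyl.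

## Compound list

1 | (2E)-3-methylpent-2-en-4-yn-1-ol | C#C/C(C)=C/CO | starting material
2 | (2E)-3-methylpent-2-en-4-yn-1-yl propanoate | CCC(=O)OC/C=C(C)/C#C | intermediate
3 | Z(O)-boron enolate of 2 (boron in the (4S,5S)-bis-sulfonyl diazaborolidine ring) | C/C=C(\OB1N(S(=O)(=O)c2cc(C(F)(F)F)cc(C(F)(F)F)c2)[C@@H](c2ccccc2)[C@H](c2ccccc2)N1S(=O)(=O)c1cc(C(F)(F)F)cc(C(F)(F)F)c1)OC/C=C(C)/C#C | intermediate
4 | boron carboxylate of acid 5 | O=C(OB1N(S(=O)(=O)c2cc(C(F)(F)F)cc(C(F)(F)F)c2)[C@@H](c2ccccc2)[C@H](c2ccccc2)N1S(=O)(=O)c1cc(C(F)(F)F)cc(C(F)(F)F)c1)[C@@H](C)[C@@](C)(C=C)C#C | intermediate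
5 | (2S,3R)-3-ethenyl-2,3-dimethylpent-4-ynoic acid | OC(=O)[C@@H](C)[C@@](C)(C=C)C#C | intermediate
6 | ethyl (2S,3R)-3-ethenyl-2,3-dimethylpent-4-ynoate | CCOC(=O)[C@@H](C)[C@@](C)(C=C)C#C | intermediate
7 | ethyl (2S,3R)-3-ethenyl-6,6-diethoxy-2,3-dimethylhex-4-ynoate | CCOC(=O)[C@@H](C)[C@@](C)(C=C)C#CC(OCC)OCC | intermediate
8 | ethyl (2S,3R)-6,6-diethoxy-2,3-dimethyl-3-[2-(4,4,5,5-tetramethyl-1,3,2-dioxaborolan-2-yl)ethyl]hex-4-ynoate | CCOC(=O)[C@@H](C)[C@@](C)(CCB1OC(C)(C)C(C)(C)O1)C#CC(OCC)OCC | intermediate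
9 | ethyl (2S,3R)-2,3-dimethyl-6-oxo-3-[2-(4,4,5,5-tetramethyl-1,3,2-dioxaborolan-2-yl)ethyl]hex-4-ynoate | CCOC(=O)[C@@H](C)[C@@](C)(CCB1OC(C)(C)C(C)(C)O1)C#CC=O | intermediate
10 | 4-methylpenta-1,3-diene | C=CC=C(C)C | starting material
11 | ethyl (2S,3R)-3-(2-formyl-3,3-dimethylcyclohexa-1,4-dien-1-yl)-2,3-dimethyl-5-(4,4,5,5-tetramethyl-1,3,2-dioxaborolan-2-yl)pentanoate | CCOC(=O)[C@@H](C)[C@@](C)(CCB1OC(C)(C)C(C)(C)O1)C1=C(C=O)C(C)(C)C=CC1 | intermediate
12 | ethyl (2S,3R)-3-(2-formyl-3,3-dimethylcyclohex-1-en-1-yl)-2,3-dimethyl-5-(4,4,5,5-tetramethyl-1,3,2-dioxaborolan-2-yl)pentanoate | CCOC(=O)[C@@H](C)[C@@](C)(CCB1OC(C)(C)C(C)(C)O1)C1=C(C=O)C(C)(C)CCC1 | intermediate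
13 | (2S,3R)-3-[2-(hydroxymethyl)-3,3-dimethylcyclohex-1-en-1-yl]-2,3-dimethyl-5-(4,4,5,5-tetramethyl-1,3,2-dioxaborolan-2-yl)pentan-1-ol | OC[C@@H](C)[C@@](C)(CCB1OC(C)(C)C(C)(C)O1)C1=C(CO)C(C)(C)CCC1 | intermediate
14 | bis(trimethylsilyl) ether of 13 | C[Si](C)(C)OC[C@@H](C)[C@@](C)(CCB1OC(C)(C)C(C)(C)O1)C1=C(CO[Si](C)(C)C)C(C)(C)CCC1 | intermediate
15 | (2R)-but-3-en-2-ol | C=C[C@@H](C)O | starting material
16 | (2R)-but-3-en-2-yl N,N-di(propan-2-yl)carbamate | C=C[C@@H](C)OC(=O)N(C(C)C)C(C)C | intermediate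
17 | α-lithiated carbamate (lithium in place of the carbinol hydrogen of 16) | C=C[C@@]([Li])(C)OC(=O)N(C(C)C)C(C)C | intermediate
18 | lithium boronate complex from 14 and 17 | C[Si](C)(C)OC[C@@H](C)[C@@](C)(CC[B-]1(OC(C)(C)C(C)(C)O1)[C@](C)(OC(=O)N(C(C)C)C(C)C)C=C)C1=C(CO[Si](C)(C)C)C(C)(C)CCC1.[Li+] | intermediate
19 | tertiary allylic pinacol boronic ester after 1,2-migration (bis-silyl ether) | C[Si](C)(C)OC[C@@H](C)[C@@](C)(CC[C@](C)(B1OC(C)(C)C(C)(C)O1)C=C)C1=C(CO[Si](C)(C)C)C(C)(C)CCC1 | intermediate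
20 | (2S,3R,6S)-3-[2-(hydroxymethyl)-3,3-dimethylcyclohex-1-en-1-yl]-2,3,6-trimethyloct-7-ene-1,6-diol | OC[C@@H](C)[C@@](C)(CC[C@](C)(O)C=C)C1=C(CO)C(C)(C)CCC1 | intermediate
21 | (2S,3R,6S)-3-(2-formyl-3,3-dimethylcyclohex-1-en-1-yl)-6-hydroxy-2,3,6-trimethyloct-7-enal | O=C[C@@H](C)[C@@](C)(CC[C@](C)(O)C=C)C1=C(C=O)C(C)(C)CCC1 | intermediate
22 | (1S,2R,3S,4R)-4-[(3S)-3-hydroxy-3-methylpent-4-en-1-yl]-3,4,8,8-tetramethyl-1,2,3,4,5,6,7,8-octahydronaphthalene-1,2-diol | C=C[C@@](C)(O)CC[C@@]1(C)C2=C([C@H](O)[C@H](O)[C@H]1C)C(C)(C)CCC2 | intermediate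
23 | (1S,2R,3S,4R)-1-hydroxy-4-[(3S)-3-hydroxy-3-methylpent-4-en-1-yl]-3,4,8,8-tetramethyl-1,2,3,4,5,6,7,8-octahydronaphthalen-2-yl acetate (CNP0126002.2) | C=C[C@@](C)(O)CC[C@@]1(C)C2=C([C@H](O)[C@H](OC(C)=O)[C@H]1C)C(C)(C)CCC2 | target

## Step count and risks

Total steps: 14 (13 in the main line plus the preparation of carbamate 16).
Longest linear sequence: 13 steps, from 1 to 23 through steps 1–9 and 11–14.

Steps most likely to fail:

1. Step 6 (Diels–Alder reaction). The diene may reach its cisoid conformation too rarely, so that ene addition at the allylic methyl groups, stepwise [2+2] addition or thermal decay of the ynal outpaces the cycloaddition. The fallback sets out from 9 and uses an activated diene whose activating group is removed again. Mesityl oxide is converted with LiN(i-Pr)2 and Me3SiCl into 4-methyl-2-(trimethylsilyloxy)penta-1,3-diene F1. Heating 9 with this diene in toluene should give the silyl enol ether adduct F2, in which the siloxy group ("para") and the gem-dimethyl terminus ("ortho") direct to the same regiochemistry. CsF and PhNTf2 turn it into the enol triflate F3. Reduction with Pd(OAc)2, PPh3, HCO2H and n-Bu3N in DMF replaces the triflate by hydrogen and the route is rejoined at 11.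

2. Step 11 (lithiation–borylation). Borylation may occur at the γ-terminus of the lithiated allyl carbamate, or the organolithium may lose its configuration before it is trapped. The fallback sets out from 12 and builds the carbinol by cross-coupling and asymmetric epoxidation. But-2-yn-1-ol is reduced with NaAlH2(OCH2CH2OMe)2 and quenched with I2 to give (Z)-3-iodobut-2-en-1-ol F4. Suzuki–Miyaura coupling of the primary alkyl boronic ester 12 with this iodide (Pd(OAc)2, RuPhos, K3PO4, toluene–water, 80 °C) should give the (Z)-allylic alcohol F5. Sharpless asymmetric epoxidation with D-(−)-diethyl tartrate, Ti(Oi-Pr)4 and t-BuOOH should give the epoxy alcohol F6, the epoxide oxygen setting the future C13 configuration. I2, PPh3 and imidazole give the epoxy iodide F7. Zn in refluxing EtOH opens it reductively to the tertiary allylic alcohol F8. Reduction of its aldehyde and ester with i-Bu2AlH rejoins the route at 20.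

3. Step 13 (pinacol closure of ring B). Each formyl group may be reduced to the alcohol without C–C coupling, or closure may run through a non-chelated arrangement that gives the trans-diol. The fallback sets out from 21 and makes the C6–C7 bond as an alkene first. Double Wittig methylenation (Ph3PCH3Br, KN(SiMe3)2, THF, −78 to 0 °C) should give the triene F9. Ring-closing metathesis with the second-generation Grubbs catalyst in CH2Cl2 closes ring B to the conjugated ring B diene F10. OsO4 (1 equiv) in pyridine–THF at −78 °C, then aqueous NaHSO3, should dihydroxylate the electron-rich disubstituted ring alkene ahead of the vinyl carbinol, from the face opposite the C8 methyl group and the C9 side chain, and so return to the route at 22.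

## Further compounds

F1 | step 6 | 4-methyl-2-(trimethylsilyloxy)penta-1,3-diene | C=C(O[Si](C)(C)C)C=C(C)C
F2 | step 6 | ethyl (2S,3R)-3-[2-formyl-3,3-dimethyl-5-(trimethylsilyloxy)cyclohexa-1,4-dien-1-yl]-2,3-dimethyl-5-(4,4,5,5-tetramethyl-1,3,2-dioxaborolan-2-yl)pentanoate | CCOC(=O)[C@@H](C)[C@@](C)(CCB1OC(C)(C)C(C)(C)O1)C1=C(C=O)C(C)(C)C=C(O[Si](C)(C)C)C1
F3 | step 6 | ethyl (2S,3R)-3-(2-formyl-3,3-dimethyl-5-{[(trifluoromethyl)sulfonyl]oxy}cyclohexa-1,4-dien-1-yl)-2,3-dimethyl-5-(4,4,5,5-tetramethyl-1,3,2-dioxaborolan-2-yl)pentanoate | CCOC(=O)[C@@H](C)[C@@](C)(CCB1OC(C)(C)C(C)(C)O1)C1=C(C=O)C(C)(C)C=C(OS(=O)(=O)C(F)(F)F)C1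
F4 | step 11 | (2Z)-3-iodobut-2-en-1-ol | C/C(I)=C/CO
F5 | step 11 | ethyl (2S,3R,6Z)-3-(2-formyl-3,3-dimethylcyclohex-1-en-1-yl)-8-hydroxy-2,3,6-trimethyloct-6-enoate | CCOC(=O)[C@@H](C)[C@@](C)(CC/C(C)=C\CO)C1=C(C=O)C(C)(C)CCC1
F6 | step 11 | ethyl (2S,3R)-3-(2-formyl-3,3-dimethylcyclohex-1-en-1-yl)-5-[(2S,3R)-3-(hydroxymethyl)-2-methyloxiran-2-yl]-2,3-dimethylpentanoate | CCOC(=O)[C@@H](C)[C@@](C)(CC[C@]1(C)O[C@@H]1CO)C1=C(C=O)C(C)(C)CCC1
F7 | step 11 | ethyl (2S,3R)-3-(2-formyl-3,3-dimethylcyclohex-1-en-1-yl)-5-[(2S,3S)-3-(iodomethyl)-2-methyloxiran-2-yl]-2,3-dimethylpentanoate | CCOC(=O)[C@@H](C)[C@@](C)(CC[C@]1(C)O[C@@H]1CI)C1=C(C=O)C(C)(C)CCC1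
F8 | step 11 | ethyl (2S,3R,6S)-3-(2-formyl-3,3-dimethylcyclohex-1-en-1-yl)-6-hydroxy-2,3,6-trimethyloct-7-enoate | CCOC(=O)[C@@H](C)[C@@](C)(CC[C@](C)(O)C=C)C1=C(C=O)C(C)(C)CCC1
F9 | step 13 | (3S,6R,7R)-6-(2-ethenyl-3,3-dimethylcyclohex-1-en-1-yl)-3,6,7-trimethylnona-1,8-dien-3-ol | C=C[C@@H](C)[C@@](C)(CC[C@](C)(O)C=C)C1=C(C=C)C(C)(C)CCC1
F10 | step 13 | (3S)-3-methyl-5-[(1R,2R)-1,2,5,5-tetramethyl-1,2,5,6,7,8-hexahydronaphthalen-1-yl]pent-1-en-3-ol | C=C[C@@](C)(O)CC[C@@]1(C)C2=C(C=C[C@H]1C)C(C)(C)CCC2
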